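The route rests on disconnecting the C3–C4 bond of ring A. In the target, C3 (secondary) and C4 (tertiary, methyl-bearing, attached to sp2 C5 of ring B) hold oxygens on the same face, a 1,2-diol pattern that a samarium-bridged reductive coupling of two carbonyl carbons delivers directly. One SmI2 treatment therefore joins an aldehyde carbon (C3) to the acetyl carbon (C4), closes ring A and sets both carbinol centres. The precursor is a (+)-dihydrocarvone-derived cyclohexene (ring B) with acetyl on C5, methyl and a 3-oxopropyl arm on quaternary C10, and a silyl-protected 3-hydroxyprop-1-en-2-yl group on C7, so that C12 is oxygenated early and the acrylate is unveiled afterwards by simple oxidations.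

Key step: step 8

Remarks on the chemistry
- Atom labels follow eudesmane numbering: C1–C10 decalin, C11–C13 side chain on C7, C14 on C10, C15 on C4. The target is (3S,4R,7R,10S): 3β-angeloyloxy, 4β-hydroxy, 4α-methyl, 10β-methyl, 7β side chain. TBDPS = tert-butyldiphenylsilyl.
- Assumption: commercial (+)-dihydrocarvone may contain its C2 epimer; this is harmless because that centre becomes trigonal in the enamine tautomer of step 1.
- The carbon that becomes the ester carbonyl is C12, the methyl of the isopropenyl group; C13 remains the methylene.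
- Design choice: C12 is hydroxylated in step 2, when the isopropenyl group is the only alkene and C7–H is only singly allylic. An unfunctionalised isopropenyl group carried through the key step would require allylic oxidation of a skipped 5,11(13)-diene with a doubly allylic C7–H next to an acid-sensitive tertiary allylic alcohol.

Step 1
Reactants: 1 (+)-dihydrocarvone; 2 (R)-(+)-1-phenylethylamine; 3 methyl acrylate
Product: 6 methyl 3-[(1S,4R)-1-methyl-2-oxo-4-(prop-1-en-2-yl)cyclohexyl]propanoate, via ketimine 4 (not isolated), via adduct imine 5 (not isolated)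
Conditions: 2, TsOH (cat.), PhMe, reflux, Dean–Stark; then 3, THF, 60 °C; then aq AcOH, rt
Reagents that add atoms: methyl acrylate C=CC(=O)OC; water O
Why: Asymmetric Michael addition of a chiral ketimine through its more substituted secondary enamine tautomer (aza-ene type, cyclic transition state with N–H transfer): the acrylate should be delivered to the methyl-bearing carbon on the enamine face not screened by the phenyl group of the (R)-auxiliary, placing the propanoate arm trans and the C10 methyl cis to the C7 isopropenyl group (10S).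

Step 2
Reactants: 6 methyl 3-[(1S,4R)-1-methyl-2-oxo-4-(prop-1-en-2-yl)cyclohexyl]propanoate
Product: 7 methyl 3-[(1S,4R)-4-(3-hydroxyprop-1-en-2-yl)-1-methyl-2-oxocyclohexyl]propanoate
Conditions: SeO2 (cat.), t-BuOOH, CH2Cl2, rt
Reagents that add atoms: tert-butyl hydroperoxide CC(C)(C)OO (terminal oxygen source); selenium dioxide O=[Se]=O (relays the oxygen)
Why: Catalytic SeO2 allylic hydroxylation (ene reaction, then [2,3]-sigmatropic shift) of the only alkene present should functionalise the methyl terminus of the isopropenyl group, since C7–H is here a singly allylic tertiary hydrogen and the ketone α-methylene is inert at room temperature; no stereocentre is formed.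

Step 3
Reactants: 7 methyl 3-[(1S,4R)-4-(3-hydroxyprop-1-en-2-yl)-1-methyl-2-oxocyclohexyl]propanoate
Product: 8 methyl 3-[(1S,4R)-4-{3-[(tert-butyldiphenylsilyl)oxy]prop-1-en-2-yl}-1-methyl-2-oxocyclohexyl]propanoate
Conditions: TBDPSCl, imidazole, DMF, 0 °C → rt
Reagents that add atoms: tert-butyl(chloro)diphenylsilane CC(C)(C)[Si](Cl)(c1ccccc1)c1ccccc1
Why: Standard silylation of a primary allylic alcohol; the TBDPS ether is chosen because it should survive KN(SiMe3)2, i-Bu2AlH, the aqueous acid of step 6 and SmI2.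

Step 4
Reactants: 8 methyl 3-[(1S,4R)-4-{3-[(tert-butyldiphenylsilyl)oxy]prop-1-en-2-yl}-1-methyl-2-oxocyclohexyl]propanoate
Product: 10 methyl 3-[(1S,4R)-4-{3-[(tert-butyldiphenylsilyl)oxy]prop-1-en-2-yl}-1-methyl-2-{[(trifluoromethyl)sulfonyl]oxy}cyclohex-2-en-1-yl]propanoate, via potassium enolate 9 (not isolated)
Conditions: KN(SiMe3)2, THF, −78 °C; then PhNTf2, −78 → 0 °C
Reagents that add atoms: N-phenylbis(trifluoromethanesulfonimide) O=S(=O)(N(c1ccccc1)S(=O)(=O)C(F)(F)F)C(F)(F)F
Why: Enol triflate formation: the ketone is the most acidic site and can enolise only toward C6 because C10 is quaternary, so O-sulfonylation of the potassium enolate at low temperature should give the C5=C6 vinyl triflate while the less acidic ester stays untouched.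

Step 5
Reactants: 10 methyl 3-[(1S,4R)-4-{3-[(tert-butyldiphenylsilyl)oxy]prop-1-en-2-yl}-1-methyl-2-{[(trifluoromethyl)sulfonyl]oxy}cyclohex-2-en-1-yl]propanoate
Product: 11 (3R,6S)-3-{3-[(tert-butyldiphenylsilyl)oxy]prop-1-en-2-yl}-6-(3-hydroxypropyl)-6-methylcyclohex-1-en-1-yl trifluoromethanesulfonate
Conditions: i-Bu2AlH, CH2Cl2, −78 °C; aq potassium sodium tartrate (KNaC4H4O6) work-up
Reagents that add atoms: none
Why: i-Bu2AlH reduction of the methyl ester to the primary alcohol at low temperature, conditions under which a vinyl triflate and a silyl ether are inert.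

Step 6
Reactants: 11 (3R,6S)-3-{3-[(tert-butyldiphenylsilyl)oxy]prop-1-en-2-yl}-6-(3-hydroxypropyl)-6-methylcyclohex-1-en-1-yl trifluoromethanesulfonate; 12 tributyl(1-ethoxyvinyl)stannane
Product: 14 1-[(3R,6S)-3-{3-[(tert-butyldiphenylsilyl)oxy]prop-1-en-2-yl}-6-(3-hydroxypropyl)-6-methylcyclohex-1-en-1-yl]ethan-1-one, via ethoxydiene 13 (not isolated)
Conditions: 12, Pd(PPh3)4 (cat.), LiCl, THF, 65 °C; then 1 M HCl, rt
Reagents that add atoms: tributyl(1-ethoxyvinyl)stannane CCOC(=C)[Sn](CCCC)(CCCC)CCCC; water O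
Why: Stille coupling of the vinyl triflate with an α-alkoxyvinylstannane under zerovalent palladium catalysis (LiCl assists turnover of the triflate), followed in the same flask by acid hydrolysis of the 2-ethoxydiene to the C5 acetyl group, which the TBDPS ether should tolerate.

Step 7
Reactants: 14 1-[(3R,6S)-3-{3-[(tert-butyldiphenylsilyl)oxy]prop-1-en-2-yl}-6-(3-hydroxypropyl)-6-methylcyclohex-1-en-1-yl]ethan-1-one
Product: 15 3-[(1S,4R)-2-acetyl-4-{3-[(tert-butyldiphenylsilyl)oxy]prop-1-en-2-yl}-1-methylcyclohex-2-en-1-yl]propanal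
Conditions: Dess–Martin periodinane, NaHCO3, CH2Cl2, 0 °C → rt
Reagents that add atoms: none
Why: Dess–Martin oxidation of the primary alcohol to the aldehyde under buffered, non-enolising conditions, so that neither the γ-hydrogen at C7 of the enone nor the aldehyde α-position should be disturbed.

Step 8
Reactants: 15 3-[(1S,4R)-2-acetyl-4-{3-[(tert-butyldiphenylsilyl)oxy]prop-1-en-2-yl}-1-methylcyclohex-2-en-1-yl]propanal
Product: 16 (3S,4R,7R,10S)-12-[(tert-butyldiphenylsilyl)oxy]eudesma-5,11(13)-diene-3,4-diol (3β,4β-diol)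
Conditions: SmI2 (2.5 equiv), THF, high dilution, −78 → 0 °C; aq NaH2PO4/Na2HPO4 (pH 7)
Reagents that add atoms: none
Why: SmI2 transfers one electron to the aldehyde, the more easily reduced and less hindered carbonyl; the C3 ketyl, held to the acetyl oxygen through trivalent samarium, adds to the acetyl carbon C4, and a second electron transfer gives the samarium diolate, the closest known reaction type being the SmI2-mediated intramolecular pinacol cyclisation of keto aldehydes to cis-cycloalkane-1,2-diols. Ring A closes in a 6-exo-trig mode on the C4=O bond. C4 is controlled by the ring: because the C5=C6 bond of ring B holds C9 anti to C4, ring A can only form as the chair with the C10 methyl axial, so the new carbinol carbon should place C15 equatorial (over H6) and its oxygen axial on the β face, the alternative setting C15 syn-axial to the C10 methyl. C3 is controlled by chelation: the samarium bridge requires the C3 oxygen gauche to the axial C4 oxygen, which in this chair is the equatorial β position, hence the 3β,4β-cis-diol. The step needs bond formation at C4 and not at C6; this should be secured by the chelate that presents the two carbonyl carbons to each other, by the twist that quaternary C10 imposes on the acetyl group (weak conjugation with C5=C6), and by the fact that attack at C6 would be a 6-endo closure on a β-branched ring carbon leading to a bridged bicycle. The silyl ether and both alkenes are not reduced by SmI2 in THF without additives, and HMPA is left out because it would loosen the chelate.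

Step 9
Reactants: 16 (3S,4R,7R,10S)-12-[(tert-butyldiphenylsilyl)oxy]eudesma-5,11(13)-diene-3,4-diol; 17 angelic acid
Product: 19 (3S,4R,7R,10S)-12-[(tert-butyldiphenylsilyl)oxy]-4-hydroxyeudesma-5,11(13)-dien-3-yl (Z)-2-methylbut-2-enoate, via mixed anhydride 18 (not isolated)
Conditions: 17, 2,4,6-Cl3C6H2COCl, Et3N, PhMe, rt; then 16, PhMe, 80 °C
Reagents that add atoms: angelic acid C/C=C(/C)C(O)=O
Why: Yamaguchi esterification: the preformed mixed anhydride should acylate the equatorial secondary C3 hydroxyl at its less hindered angeloyl carbonyl, the tertiary C4 hydroxyl being unreactive, and the absence of a nucleophilic catalyst should preserve the Z geometry; acylating at this point also removes the free 1,2-diol before the oxidations.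

Step 10
Reactants: 19 (3S,4R,7R,10S)-12-[(tert-butyldiphenylsilyl)oxy]-4-hydroxyeudesma-5,11(13)-dien-3-yl (Z)-2-methylbut-2-enoate
Product: 20 (3S,4R,7R,10S)-4,12-dihydroxyeudesma-5,11(13)-dien-3-yl (Z)-2-methylbut-2-enoate
Conditions: Bu4NF, AcOH, THF, 0 °C → rt
Reagents that add atoms: none
Why: Fluoride-mediated cleavage of the primary silyl ether; buffering with AcOH keeps the medium non-basic, so the angelate should neither migrate nor isomerise and the doubly allylic C7–H stays untouched.

Step 11
Reactants: 20 (3S,4R,7R,10S)-4,12-dihydroxyeudesma-5,11(13)-dien-3-yl (Z)-2-methylbut-2-enoate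
Product: 21 (3S,4R,7R,10S)-4-hydroxy-12-oxoeudesma-5,11(13)-dien-3-yl (Z)-2-methylbut-2-enoate
Conditions: MnO2, CH2Cl2, rt
Reagents that add atoms: none
Why: MnO2 oxidises allylic alcohols selectively, so only the primary C12 hydroxyl should be converted to the enal; the tertiary C4 hydroxyl cannot be oxidised and, with C3 acylated, no vicinal diol is open to glycol cleavage.

Step 12
Reactants: 21 (3S,4R,7R,10S)-4-hydroxy-12-oxoeudesma-5,11(13)-dien-3-yl (Z)-2-methylbut-2-enoate
Product: 22 (3S,4R,7R,10S)-4-hydroxy-3-{[(Z)-2-methylbut-2-enoyl]oxy}eudesma-5,11(13)-dien-12-oic acid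
Conditions: NaClO2, NaH2PO4, 2-methyl-2-butene, t-BuOH/H2O, 0 °C → rt
Reagents that add atoms: sodium chlorite [Na+].[O-]Cl=O
Why: Pinnick oxidation converts the α-substituted acrolein to the acrylic acid in a mildly acidic buffer, 2-methyl-2-butene trapping the hypochlorous acid before it can attack the C5=C6 alkene.

Step 13
Reactants: 22 (3S,4R,7R,10S)-4-hydroxy-3-{[(Z)-2-methylbut-2-enoyl]oxy}eudesma-5,11(13)-dien-12-oic acid
Product: 23 methyl (3S,4R,7R,10S)-4-hydroxy-3-{[(Z)-2-methylbut-2-enoyl]oxy}eudesma-5,11(13)-dien-12-oate (target, CNP0283268.1)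
Conditions: Me3SiCHN2, PhMe/MeOH, 0 °C
Reagents that add atoms: (trimethylsilyl)diazomethane C[Si](C)(C)C=[N+]=[N-]
Why: O-Methylation of the carboxylic acid by diazomethane generated in situ from Me3SiCHN2 and methanol proceeds under neutral conditions, which should avoid migration of the C11=C13 bond into conjugation with C5=C6 and keep the angelate Z.

Compound list
1 | (+)-dihydrocarvone, (2R,5R)-2-methyl-5-(prop-1-en-2-yl)cyclohexan-1-one | CC(=C)[C@H]1CC(=O)[C@H](C)CC1 | starting material
2 | (R)-(+)-1-phenylethylamine | C[C@@H](N)c1ccccc1 | starting material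
3 | methyl acrylate | C=CC(=O)OC | starting material
4 | ketimine of 1 and 2, (5R)-2-methyl-N-[(1R)-1-phenylethyl]-5-(prop-1-en-2-yl)cyclohexan-1-imine (C2 labile) | CC(=C)[C@H]1CC(=N[C@H](C)c2ccccc2)C(C)CC1 | intermediate
5 | adduct imine, methyl 3-[(1S,4R)-1-methyl-2-{[(1R)-1-phenylethyl]imino}-4-(prop-1-en-2-yl)cyclohexyl]propanoate | CC(=C)[C@H]1CC(=N[C@H](C)c2ccccc2)[C@](C)(CCC(=O)OC)CC1 | intermediate
6 | methyl 3-[(1S,4R)-1-methyl-2-oxo-4-(prop-1-en-2-yl)cyclohexyl]propanoate | CC(=C)[C@H]1CC(=O)[C@](C)(CCC(=O)OC)CC1 | intermediate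
7 | methyl 3-[(1S,4R)-4-(3-hydroxyprop-1-en-2-yl)-1-methyl-2-oxocyclohexyl]propanoate | OCC(=C)[C@H]1CC(=O)[C@](C)(CCC(=O)OC)CC1 | intermediate
8 | methyl 3-[(1S,4R)-4-{3-[(tert-butyldiphenylsilyl)oxy]prop-1-en-2-yl}-1-methyl-2-oxocyclohexyl]propanoate | CC(C)(C)[Si](c2ccccc2)(c3ccccc3)OCC(=C)[C@H]1CC(=O)[C@](C)(CCC(=O)OC)CC1 | intermediate
9 | potassium (3R,6S)-3-{3-[(tert-butyldiphenylsilyl)oxy]prop-1-en-2-yl}-6-(3-methoxy-3-oxopropyl)-6-methylcyclohex-1-en-1-olate | CC(C)(C)[Si](c2ccccc2)(c3ccccc3)OCC(=C)[C@H]1C=C([O-])[C@](C)(CCC(=O)OC)CC1.[K+] | intermediate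
10 | methyl 3-[(1S,4R)-4-{3-[(tert-butyldiphenylsilyl)oxy]prop-1-en-2-yl}-1-methyl-2-{[(trifluoromethyl)sulfonyl]oxy}cyclohex-2-en-1-yl]propanoate | CC(C)(C)[Si](c2ccccc2)(c3ccccc3)OCC(=C)[C@H]1C=C(OS(=O)(=O)C(F)(F)F)[C@](C)(CCC(=O)OC)CC1 | intermediate
11 | (3R,6S)-3-{3-[(tert-butyldiphenylsilyl)oxy]prop-1-en-2-yl}-6-(3-hydroxypropyl)-6-methylcyclohex-1-en-1-yl trifluoromethanesulfonate | CC(C)(C)[Si](c2ccccc2)(c3ccccc3)OCC(=C)[C@H]1C=C(OS(=O)(=O)C(F)(F)F)[C@](C)(CCCO)CC1 | intermediate
12 | tributyl(1-ethoxyvinyl)stannane | CCOC(=C)[Sn](CCCC)(CCCC)CCCC | starting material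
13 | 3-[(1S,4R)-4-{3-[(tert-butyldiphenylsilyl)oxy]prop-1-en-2-yl}-2-(1-ethoxyvinyl)-1-methylcyclohex-2-en-1-yl]propan-1-ol | CC(C)(C)[Si](c2ccccc2)(c3ccccc3)OCC(=C)[C@H]1C=C(C(=C)OCC)[C@](C)(CCCO)CC1 | intermediate
14 | 1-[(3R,6S)-3-{3-[(tert-butyldiphenylsilyl)oxy]prop-1-en-2-yl}-6-(3-hydroxypropyl)-6-methylcyclohex-1-en-1-yl]ethan-1-one | CC(C)(C)[Si](c2ccccc2)(c3ccccc3)OCC(=C)[C@H]1C=C(C(C)=O)[C@](C)(CCCO)CC1 | intermediate
15 | 3-[(1S,4R)-2-acetyl-4-{3-[(tert-butyldiphenylsilyl)oxy]prop-1-en-2-yl}-1-methylcyclohex-2-en-1-yl]propanal (key-step precursor) | CC(C)(C)[Si](c2ccccc2)(c3ccccc3)OCC(=C)[C@H]1C=C(C(C)=O)[C@](C)(CCC=O)CC1 | intermediate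
16 | (3S,4R,7R,10S)-12-[(tert-butyldiphenylsilyl)oxy]eudesma-5,11(13)-diene-3,4-diol (key-step product, 3β,4β) | CC(C)(C)[Si](c2ccccc2)(c3ccccc3)OCC(=C)[C@H]1C=C4[C@](C)(CC[C@H](O)[C@]4(C)O)CC1 | intermediate
17 | angelic acid, (Z)-2-methylbut-2-enoic acid | C/C=C(/C)C(O)=O | starting material
18 | (Z)-2-methylbut-2-enoic 2,4,6-trichlorobenzoic anhydride | C/C=C(/C)C(=O)OC(=O)c1c(Cl)cc(Cl)cc1Cl | intermediate
19 | (3S,4R,7R,10S)-12-[(tert-butyldiphenylsilyl)oxy]-4-hydroxyeudesma-5,11(13)-dien-3-yl (Z)-2-methylbut-2-enoate | CC(C)(C)[Si](c2ccccc2)(c3ccccc3)OCC(=C)[C@H]1C=C4[C@](C)(CC[C@H](OC(=O)/C(C)=C\C)[C@]4(C)O)CC1 | intermediate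
20 | (3S,4R,7R,10S)-4,12-dihydroxyeudesma-5,11(13)-dien-3-yl (Z)-2-methylbut-2-enoate | OCC(=C)[C@H]1C=C2[C@](C)(CC[C@H](OC(=O)/C(C)=C\C)[C@]2(C)O)CC1 | intermediate
21 | (3S,4R,7R,10S)-4-hydroxy-12-oxoeudesma-5,11(13)-dien-3-yl (Z)-2-methylbut-2-enoate | O=CC(=C)[C@H]1C=C2[C@](C)(CC[C@H](OC(=O)/C(C)=C\C)[C@]2(C)O)CC1 | intermediate
22 | (3S,4R,7R,10S)-4-hydroxy-3-{[(Z)-2-methylbut-2-enoyl]oxy}eudesma-5,11(13)-dien-12-oic acid | OC(=O)C(=C)[C@H]1C=C2[C@](C)(CC[C@H](OC(=O)/C(C)=C\C)[C@]2(C)O)CC1 | intermediate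
23 | methyl (3S,4R,7R,10S)-4-hydroxy-3-{[(Z)-2-methylbut-2-enoyl]oxy}eudesma-5,11(13)-dien-12-oate (CNP0283268.1) | C=C(C(=O)OC)[C@H]1C=C2[C@](C)(CC[C@H](OC(=O)/C(C)=C\C)[C@]2(C)O)CC1 | target

Total step count: 13. Longest linear sequence: 13 steps (1 → 23).

Steps most likely to fail

Step 8 (key step). The ketyl may add in a conjugate sense to C6 instead of to the acetyl carbon, the carbonyl groups may be reduced without coupling, or an open, non-chelated transition state may erode the cis selectivity. The fallback sets out from 15 and replaces the radical coupling by a polar umpolung closure of the same bond. An N-heterocyclic carbene generated from 2-(pentafluorophenyl)-6,7-dihydro-5H-pyrrolo[2,1-c][1,2,4]triazol-2-ium tetrafluoroborate and Et3N in THF at rt should effect an intramolecular crossed aldehyde–ketone benzoin reaction. The acyl anion equivalent at C3 adds to the acetyl carbon, under the same chair preference (C15 equatorial), to give the α-ketol (4R,7R,10S)-12-[(tert-butyldiphenylsilyl)oxy]-4-hydroxyeudesma-5,11(13)-dien-3-one F1. Reduction with NaBH4 in MeOH at −40 °C should then deliver hydride axially at C3 from the α face, giving the equatorial 3β-alcohol and returning to the route at 16.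

Step 2. Over-oxidation to the enal and competing hydrogen abstraction at C7 in the ene step may lower the amount of primary allylic alcohol. The fallback sets out from 6 and introduces the C12 heteroatom by ene-type chlorination instead. Ca(OCl)2 with solid CO2 in CH2Cl2/H2O at 0 °C should give methyl 3-[(1S,4R)-4-(3-chloroprop-1-en-2-yl)-1-methyl-2-oxocyclohexyl]propanoate F2. Displacement with KOAc and catalytic 18-crown-6 in DMF at 50 °C gives methyl 3-[(1S,4R)-4-(3-acetoxyprop-1-en-2-yl)-1-methyl-2-oxocyclohexyl]propanoate F3. Methanolysis with K2CO3 in MeOH at 0 °C returns to the route at 7.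

Step 9. Geometrical isomerisation of the activated angeloyl unit to the tigloyl isomer may occur, or acylation of the hindered C3 hydroxyl may be slow enough to allow it. The fallback sets out from 16 and builds the Z double bond on the ester instead of transferring it. Esterification with 2-[bis(2,2,2-trifluoroethoxy)phosphoryl]propanoic acid (DCC, catalytic DMAP, CH2Cl2, rt) gives (3S,4R,7R,10S)-12-[(tert-butyldiphenylsilyl)oxy]-4-hydroxyeudesma-5,11(13)-dien-3-yl 2-[bis(2,2,2-trifluoroethoxy)phosphoryl]propanoate F4. Still–Gennari olefination (KN(SiMe3)2, 18-crown-6, THF, −78 °C, then acetaldehyde) should form the (Z)-2-methylbut-2-enoate and return to the route at 19.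

Further compounds
F1 | step 8 | (4R,7R,10S)-12-[(tert-butyldiphenylsilyl)oxy]-4-hydroxyeudesma-5,11(13)-dien-3-one | CC(C)(C)[Si](c2ccccc2)(c3ccccc3)OCC(=C)[C@H]1C=C4[C@](C)(CCC(=O)[C@]4(C)O)CC1
F2 | step 2 | methyl 3-[(1S,4R)-4-(3-chloroprop-1-en-2-yl)-1-methyl-2-oxocyclohexyl]propanoate | ClCC(=C)[C@H]1CC(=O)[C@](C)(CCC(=O)OC)CC1
F3 | step 2 | methyl 3-[(1S,4R)-4-(3-acetoxyprop-1-en-2-yl)-1-methyl-2-oxocyclohexyl]propanoate | CC(=O)OCC(=C)[C@H]1CC(=O)[C@](C)(CCC(=O)OC)CC1
F4 | step 9 | (3S,4R,7R,10S)-12-[(tert-butyldiphenylsilyl)oxy]-4-hydroxyeudesma-5,11(13)-dien-3-yl 2-[bis(2,2,2-trifluoroethoxy)phosphoryl]propanoate | CC(C)(C)[Si](c2ccccc2)(c3ccccc3)OCC(=C)[C@H]1C=C4[C@](C)(CC[C@H](OC(=O)C(C)P(=O)(OCC(F)(F)F)OCC(F)(F)F)[C@]4(C)O)CC1
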